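**Plan**

1. Retrosynthesis: both cyclopentanols are opened first by a retro carbonyl-ene reaction (ring bond between the carbinol carbon and the isopropenyl-bearing carbon). This leaves a C2-symmetric bis(oxanyl) dialdehyde with two prenyl ends; each CHO is traced back through CH2OH to a 1,1-disubstituted alkene. Each oxane (O1, C2 carrying the side chain, C3, C4, C5 alkylidene, C6) is then cut at O1–C2 and at C3–C4.
2. Enabling feature: in each oxane, O1–C6–C5(=CH)–C4 is a 2-alkylidenepropane-1,3-diyl unit with both CH2 arms on one sp2 carbon. Both rings can therefore come from one symmetric bis(5-alkylidene-1,3-dioxan-2-one), used twice as an O/C 1,4-dipole (alkoxide at O1, π-allyl terminus at C4), while C2–C3 are the two carbons of a nitroalkene.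
3. Forward: a C12 bis-carbonate (double Wittig of a C4 bis-ylide with two molecules of 2,2-dimethyl-1,3-dioxan-5-one) and two C10 nitrodienes (homoprenyl bromide + acetaldehyde imine, then CH2O, then MeNO2) are joined in one palladium-catalysed operation. It makes O1–C2 and then closes both oxanes through C3–C4. Hydroboration, removal of NO2, oxidation and a final double carbonyl-ene reaction (both cyclopentanols) follow; no protecting group is used.
4. Stereochemistry: C2 of each oxane from the chiral palladium catalyst (achiral partners); the (Z)-alkenes from the syn preference of the substituted π-allyl; the adjacent side-chain centre from anti-selective 9-BBN hydroboration next to C2; the carbinol and isopropenyl centres from the ene transition state.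

Key step: step 7

Remark: the sense of induction of the diphosphine ligand at C2 of the oxane in step 7 is not assigned in advance; the ligand enantiomer that proves to give 15 as drawn is used.
Remark: the nitro-bearing carbon C3 of 15–17 is drawn trans to the C2 side chain; it is base-labile and is removed in step 9, so either epimer serves.
Remark: in the two-directional steps both identical ends react under the same conditions, so the monofunctional partner or reagent is taken in two equivalents plus a small excess; singly converted species are not listed separately.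

**Route**

Step 1
Reactants: 1 butane-1,4-diylbis(triphenylphosphonium) dibromide; 2 2,2-dimethyl-1,3-dioxan-5-one (two equivalents plus a small excess)
Product: 4 5,5'-(butane-1,4-diylidene)bis(2,2-dimethyl-1,3-dioxane), via bis-ylide 3 (not isolated)
Conditions: KN(SiMe3)2 (2.1 equiv), THF, 0 °C; then 2 (2.2 equiv), −78 °C → rt
Reagents that add atoms: none
Why: a double Wittig olefination, in which each of the two non-stabilized ylide carbons of 3 takes up one molecule of the symmetric, activated ketone 2, should give the bis(alkylidene) acetonide, with no E/Z question because both ring arms are identical.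

Step 2
Reactants: 4 5,5'-(butane-1,4-diylidene)bis(2,2-dimethyl-1,3-dioxane)
Product: 5 2,7-bis(hydroxymethyl)octa-2,6-diene-1,8-diol
Conditions: AcOH/H2O (4:1), rt
Reagents that add atoms: none
Why: mild acid hydrolysis of the two acetonides should free the tetraol without touching the trisubstituted alkenes.

Step 3
Reactants: 5 2,7-bis(hydroxymethyl)octa-2,6-diene-1,8-diol
Product: 6 5,5'-(butane-1,4-diylidene)bis(1,3-dioxan-2-one)
Conditions: ClCO2Et (2.2 equiv), Et3N, THF, 0 °C
Reagents that add atoms: ethyl chloroformate, CCOC(Cl)=O
Why: acylation of one hydroxyl of each 1,3-diol and base-induced ring closure with loss of ethanol is the standard route to six-membered cyclic carbonates of 2-alkylidenepropane-1,3-diols.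

Step 4
Reactants: 7 N-tert-butylethanimine (acetaldehyde tert-butylimine); 8 5-bromo-2-methylpent-2-ene
Product: 11 6-methylhept-5-enal, via lithiated imine 9 (not isolated), via alkylated imine 10 (not isolated)
Conditions: LiN(i-Pr)2, THF, −78 → 0 °C; then 8, −78 °C → rt; then aq. oxalic acid, Et2O, rt
Reagents that add atoms: water, O
Why: alkylation of the metalloenamine of acetaldehyde with a primary bromide, followed by imine hydrolysis, is a reliable two-carbon homologation to the aldehyde.

Step 5
Reactants: 11 6-methylhept-5-enal
Product: 12 6-methyl-2-methylidenehept-5-enal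
Conditions: CH2O (37% aq.), pyrrolidine (cat.), propanoic acid (cat.), i-PrOH, 45 °C
Reagents that add atoms: formaldehyde, C=O
Why: an amine-catalysed Mannich condensation/elimination should install the α-methylene group, which later becomes the carbinol carbon of the cyclopentanol.

Step 6
Reactants: 12 6-methyl-2-methylidenehept-5-enal
Product: 14 (E)-7-methyl-3-methylidene-1-nitroocta-1,6-diene, via nitro alcohol 13 (not isolated)
Conditions: MeNO2 (excess), KOt-Bu (cat.), THF/t-BuOH, 0 °C, short contact; aqueous work-up; then MsCl, Et3N, CH2Cl2, −30 → 0 °C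
Reagents that add atoms: nitromethane, C[N+](=O)[O-]
Why: a kinetically controlled Henry 1,2-addition at low temperature followed by mesylation/E1cB elimination should give the (E)-nitrodiene, to be used cold and at once.

Step 7
Reactants: 6 5,5'-(butane-1,4-diylidene)bis(1,3-dioxan-2-one); 14 (E)-7-methyl-3-methylidene-1-nitroocta-1,6-diene (two equivalents plus a small excess, added slowly)
Product: 15 (1Z,4Z)-1,4-bis[(5R,6S)-6-(6-methylhepta-1,5-dien-2-yl)-5-nitrooxan-3-ylidene]butane
Conditions: Pd2(dba)3·CHCl3 (cat.), DACH-phenyl Trost ligand (cat., enantiomer chosen for the drawn configuration), toluene, 0 °C → rt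
Reagents that add atoms: none
Why: Proposed new method: zerovalent palladium ionizes one allylic C–O bond of each cyclic carbonate and CO2 is lost, giving a zwitterionic π-allylpalladium that carries a CH2O− arm on its central carbon; this alkoxide adds reversibly to the β-carbon of the nitroalkene (oxa-Michael addition, O1–C2) and the resulting nitronate carbon then attacks the unsubstituted CH2 terminus of the π-allyl, which forms C3–C4, closes the oxane and frees the catalyst, the closest known reaction types being the palladium-catalysed decarboxylative (4+2) annulation of 5-methylidene-1,3-dioxan-2-one with electron-poor alkenes and the Tsuji–Trost C-allylation of nitronates (new here: an alkylidene-substituted carbonate, a nitrodiene acceptor and the two-fold mode). Each six-membered ring closes in a 6-exo-tet manner, the nitronate carbon displacing palladium from the CH2 terminus while the C5=CH bond stays exocyclic. C2 is set in the ring-closing event under control of the chiral ligand, because the oxa-Michael step is reversible and only the faster-cyclizing nitronate is drained; the nitro centre C3 is expected to settle trans to the C2 substituent under the basic conditions and is erased in step 9. The (Z) geometry follows from the π-allyl: its 1-alkyl substituent prefers the syn position, cis to the CH2O arm, whichever of the two equivalent C–O bonds ionizes, so no geometric information has to be brought in. The step needs attack at the CH2 terminus and not at the substituted one (both would give six-membered rings), which the preference of stabilized, bulky nucleophiles for the less hindered terminus of a palladium-bound allyl should secure; it needs 1,4- instead of 1,6-addition to the nitrodiene, secured by reversibility of the oxygen addition and by the fact that only the 1,4-adduct can close a six-membered ring through its nitronate carbon; and it needs C- instead of O-allylation of the nitronate, the normal course with π-allylpalladium. Both partners are achiral and the reaction is two-directional, so the minor sense of induction should end mostly in the meso isomer, which is a separable diastereomer.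

Step 8
Reactants: 15 (1Z,4Z)-1,4-bis[(5R,6S)-6-(6-methylhepta-1,5-dien-2-yl)-5-nitrooxan-3-ylidene]butane
Product: 17 (1Z,4Z)-1,4-bis{(5R,6S)-6-[(2S)-1-hydroxy-6-methylhept-5-en-2-yl]-5-nitrooxan-3-ylidene}butane, via bis(alkylborane) 16 (not isolated)
Conditions: 9-BBN (2.5 equiv), THF, 0 °C → rt; then H2O2 (30%), aq. NaH2PO4/Na2HPO4 buffer (pH 7), MeOH, 0 °C → rt
Reagents that add atoms: 9-BBN, B1C2CCCC1CCC2 (boron and its C8 ring are present in 16 only); hydrogen peroxide, OO
Why: 9-BBN should hydroborate only the two 1,1-disubstituted alkenes (the four trisubstituted ones react far more slowly) and add anti to the ring carbon C3 with the C2–H eclipsing the alkene, the known anti-selective hydroboration next to an oxygen-bearing stereocentre, which sets the side-chain centre; buffered oxidation avoids base-induced opening of the β-alkoxy nitro unit.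

Step 9
Reactants: 17 (1Z,4Z)-1,4-bis{(5R,6S)-6-[(2S)-1-hydroxy-6-methylhept-5-en-2-yl]-5-nitrooxan-3-ylidene}butane
Product: 18 (1Z,4Z)-1,4-bis{(6R)-6-[(2S)-1-hydroxy-6-methylhept-5-en-2-yl]oxan-3-ylidene}butane
Conditions: Bu3SnH (large excess, high concentration), AIBN (portionwise), toluene, 110 °C
Reagents that add atoms: none
Why: radical denitration of the secondary nitro groups by the tin hydride chain should replace NO2 by H; the step is placed after the hydroboration so that the C3 radical has no neighbouring vinyl group for a 1,2-vinyl shift, and the high hydride concentration should outrun hydrogen transfer from or cyclization onto the prenyl end.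

Step 10
Reactants: 18 (1Z,4Z)-1,4-bis{(6R)-6-[(2S)-1-hydroxy-6-methylhept-5-en-2-yl]oxan-3-ylidene}butane
Product: 19 (1Z,4Z)-1,4-bis{(6R)-6-[(2R)-6-methyl-1-oxohept-5-en-2-yl]oxan-3-ylidene}butane
Conditions: Dess–Martin periodinane, NaHCO3, CH2Cl2, 0 °C → rt; used at once
Reagents that add atoms: none
Why: a buffered Dess–Martin oxidation should give the dialdehyde without epimerizing the α-centre or eliminating the β-ring oxygen (the descriptor changes from S to R only through the priority rules).

Step 11
Reactants: 19 (1Z,4Z)-1,4-bis{(6R)-6-[(2R)-6-methyl-1-oxohept-5-en-2-yl]oxan-3-ylidene}butane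
Product: 20 testudinariol A
Conditions: Me2AlCl (2.2 equiv), CH2Cl2, −78 → −20 °C; aq. potassium sodium tartrate (KNaC4H4O6)
Reagents that add atoms: none
Why: a Lewis acid-promoted intramolecular carbonyl-ene reaction of each aldehyde with its prenyl alkene should close the five-membered rings through a transition state in which the carbonyl oxygen reaches a methyl hydrogen (OH cis to isopropenyl) and the bulky oxanyl group sits on the outer face (trans to OH), mirroring the presumed biosynthetic ring closure.

**Compound list**

1 | butane-1,4-diylbis(triphenylphosphonium) dibromide | [Br-].[Br-].c1ccccc1[P+](c1ccccc1)(c1ccccc1)CCCC[P+](c1ccccc1)(c1ccccc1)c1ccccc1 | starting material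
2 | 2,2-dimethyl-1,3-dioxan-5-one | CC1(C)OCC(=O)CO1 | starting material
3 | butane-1,4-diylidenebis(triphenylphosphorane), bis-ylide (not isolated) | c1ccccc1P(c1ccccc1)(c1ccccc1)=CCCC=P(c1ccccc1)(c1ccccc1)c1ccccc1 | intermediate
4 | 5,5'-(butane-1,4-diylidene)bis(2,2-dimethyl-1,3-dioxane) | CC1(C)OCC(=CCCC=C2COC(C)(C)OC2)CO1 | intermediate
5 | 2,7-bis(hydroxymethyl)octa-2,6-diene-1,8-diol | OCC(CO)=CCCC=C(CO)CO | intermediate
6 | 5,5'-(butane-1,4-diylidene)bis(1,3-dioxan-2-one) | O=C1OCC(=CCCC=C2COC(=O)OC2)CO1 | intermediate
7 | N-tert-butylethanimine | CC=NC(C)(C)C | starting material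
8 | 5-bromo-2-methylpent-2-ene | CC(C)=CCCBr | starting material
9 | lithium tert-butyl(ethenyl)azanide, lithiated imine (not isolated) | C=CN([Li])C(C)(C)C | intermediate
10 | N-tert-butyl-6-methylhept-5-en-1-imine (not isolated) | CC(C)=CCCCC=NC(C)(C)C | intermediate
11 | 6-methylhept-5-enal | CC(C)=CCCCC=O | intermediate
12 | 6-methyl-2-methylidenehept-5-enal | CC(C)=CCCC(=C)C=O | intermediate
13 | 7-methyl-3-methylidene-1-nitrooct-6-en-2-ol, racemic (not isolated) | CC(C)=CCCC(=C)C(O)C[N+](=O)[O-] | intermediate
14 | (E)-7-methyl-3-methylidene-1-nitroocta-1,6-diene | CC(C)=CCCC(=C)/C=C/[N+](=O)[O-] | intermediate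
15 | (1Z,4Z)-1,4-bis[(5R,6S)-6-(6-methylhepta-1,5-dien-2-yl)-5-nitrooxan-3-ylidene]butane | C(/C=C1/C[C@@H]([N+](=O)[O-])[C@H](C(=C)CCC=C(C)C)OC1)C/C=C1/C[C@@H]([N+](=O)[O-])[C@H](C(=C)CCC=C(C)C)OC1 | intermediate
16 | bis(B-alkyl-9-borabicyclo[3.3.1]nonane) from 15, boron on each new CH2 (not isolated) | C(/C=C1/C[C@@H]([N+](=O)[O-])[C@H]([C@H](CB2C3CCCC2CCC3)CCC=C(C)C)OC1)C/C=C1/C[C@@H]([N+](=O)[O-])[C@H]([C@H](CB2C3CCCC2CCC3)CCC=C(C)C)OC1 | intermediate
17 | (1Z,4Z)-1,4-bis{(5R,6S)-6-[(2S)-1-hydroxy-6-methylhept-5-en-2-yl]-5-nitrooxan-3-ylidene}butane | C(/C=C1/C[C@@H]([N+](=O)[O-])[C@H]([C@H](CO)CCC=C(C)C)OC1)C/C=C1/C[C@@H]([N+](=O)[O-])[C@H]([C@H](CO)CCC=C(C)C)OC1 | intermediate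
18 | (1Z,4Z)-1,4-bis{(6R)-6-[(2S)-1-hydroxy-6-methylhept-5-en-2-yl]oxan-3-ylidene}butane | C(/C=C1/CC[C@H]([C@H](CO)CCC=C(C)C)OC1)C/C=C1/CC[C@H]([C@H](CO)CCC=C(C)C)OC1 | intermediate
19 | (1Z,4Z)-1,4-bis{(6R)-6-[(2R)-6-methyl-1-oxohept-5-en-2-yl]oxan-3-ylidene}butane | C(/C=C1/CC[C@H]([C@H](C=O)CCC=C(C)C)OC1)C/C=C1/CC[C@H]([C@H](C=O)CCC=C(C)C)OC1 | intermediate
20 | testudinariol A, (1Z,4Z)-1,4-bis{(6R)-6-[(1S,2S,3R)-2-hydroxy-3-(prop-1-en-2-yl)cyclopentyl]oxan-3-ylidene}butane | C=C(C)[C@H]1CC[C@H]([C@H]2CC/C(=C/CC/C=C3/CC[C@H]([C@H]4CC[C@H](C(=C)C)[C@@H]4O)OC3)CO2)[C@H]1O | target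

**Step count and risks**

Total steps: 11. Longest linear sequence: 8 steps (steps 4–11 from 7 and 8; equally steps 1–3 and 7–11 from 1 and 2).

Steps most likely to fail:

Step 7 (proposed new method). The ring closure may lose against oligomerization of the nitrodiene by nitronate-to-nitroalkene addition. The nitronate may attack the substituted allyl terminus. The ligand may exert too little control at C2 of the oxane. The substituent on the central allyl carbon may weaken the syn preference, or the π-allyl may be trapped before its syn/anti equilibration, and either would erode the alkene geometry. The fallback uses known reaction types only, sets out from 6 and 12, and returns at 15. A Pd(PPh3)4-catalysed decarboxylative Tsuji–Trost allylation of nitromethane with 6 should give (2Z,6Z)-2,7-bis(2-nitroethyl)octa-2,6-diene-1,8-diol F1, with the same syn-allyl control of geometry and the C3–C4 bond now made intermolecularly; geometric isomers could be separated at this diol stage. A double Henry addition of F1 to enal 12 gives the bis(β-nitro alcohol) (2Z,6Z)-2,7-bis(3-hydroxy-8-methyl-4-methylidene-2-nitronon-7-en-1-yl)octa-2,6-diene-1,8-diol F2. Dehydration with dicyclohexylcarbodiimide and CuCl gives the bis(nitroalkene) diol (2Z,6Z)-2,7-bis(8-methyl-4-methylidene-2-nitronona-2,7-dien-1-yl)octa-2,6-diene-1,8-diol F3. An intramolecular oxa-Michael addition of the two primary allylic hydroxyls, catalysed by a cinchona-derived squaramide, then closes both oxanes, in this variant through O1–C2, and gives 15.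

Step 9. C–N homolysis of a secondary nitro group is slow. Oxime formation, hydrogen transfer from the allylic CH2 of the prenyl chain, or 6-exo cyclization of the C3 radical onto the prenyl alkene may compete. The fallback sets out from 17 and returns at 18. Reduction of both nitro groups with Zn/AcOH gives the bis(primary amine) (1Z,4Z)-1,4-bis{(5R,6S)-5-amino-6-[(2S)-1-hydroxy-6-methylhept-5-en-2-yl]oxan-3-ylidene}butane F4. Reductive deamination with hydroxylamine-O-sulfonic acid and aq. NaOH (through the monoalkyldiazene, with loss of N2) gives 18 without a long-lived carbon radical.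

Step 6. Nitronate may add in conjugate fashion to the unhindered methylidene terminus of enal 12, and enal or nitrodiene may polymerize. The fallback sets out from 12 and returns at 14. Conjugate addition of PhSeH masks the methylidene as 6-methyl-2-[(phenylselanyl)methyl]hept-5-enal F5. Henry addition of nitromethane and MsCl/Et3N dehydration give (E)-7-methyl-1-nitro-3-[(phenylselanyl)methyl]octa-1,6-diene F6. Oxidation with H2O2 at 0 °C gives the selenoxide (E)-7-methyl-1-nitro-3-[(phenylseleninyl)methyl]octa-1,6-diene F7, whose syn-elimination at room temperature can only run towards the single β-hydrogen and restores the methylidene of 14.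

Further compounds
F1 | step 7 | (2Z,6Z)-2,7-bis(2-nitroethyl)octa-2,6-diene-1,8-diol | OC/C(CC[N+](=O)[O-])=C\CC/C=C(\CO)CC[N+](=O)[O-]
F2 | step 7 | (2Z,6Z)-2,7-bis(3-hydroxy-8-methyl-4-methylidene-2-nitronon-7-en-1-yl)octa-2,6-diene-1,8-diol, diastereomer mixture | OC/C(CC([N+](=O)[O-])C(O)C(=C)CCC=C(C)C)=C\CC/C=C(\CO)CC([N+](=O)[O-])C(O)C(=C)CCC=C(C)C
F3 | step 7 | (2Z,6Z)-2,7-bis(8-methyl-4-methylidene-2-nitronona-2,7-dien-1-yl)octa-2,6-diene-1,8-diol | OC/C(CC(=CC(=C)CCC=C(C)C)[N+](=O)[O-])=C\CC/C=C(\CO)CC(=CC(=C)CCC=C(C)C)[N+](=O)[O-]
F4 | step 9 | (1Z,4Z)-1,4-bis{(5R,6S)-5-amino-6-[(2S)-1-hydroxy-6-methylhept-5-en-2-yl]oxan-3-ylidene}butane | C(/C=C1/C[C@@H](N)[C@H]([C@H](CO)CCC=C(C)C)OC1)C/C=C1/C[C@@H](N)[C@H]([C@H](CO)CCC=C(C)C)OC1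
F5 | step 6 | 6-methyl-2-[(phenylselanyl)methyl]hept-5-enal, racemic | CC(C)=CCCC(C[Se]c1ccccc1)C=O
F6 | step 6 | (E)-7-methyl-1-nitro-3-[(phenylselanyl)methyl]octa-1,6-diene, racemic | CC(C)=CCCC(C[Se]c1ccccc1)/C=C/[N+](=O)[O-]
F7 | step 6 | (E)-7-methyl-1-nitro-3-[(phenylseleninyl)methyl]octa-1,6-diene | CC(C)=CCCC(C[Se](=O)c1ccccc1)/C=C/[N+](=O)[O-]
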